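## Retrosynthetic overview

1. Feature: the benzo ring of the coumarin (C4a, C5, C6, C7, C8, C8a) carries oxygen at C5, C7 and C8a, the 1,3,5-pattern of a folded triketide. With O7 alone etherified, O5 and O8a are interchangeable, so the lactone may close on either phenol.
2. Target ⇐ acetonide hydrolysis ⇐ 5-hydroxy-7-alkoxycoumarin acetonide ⇐ E→Z photoisomerisation and lactonisation of a tert-butyl 2,6-dihydroxy-4-alkoxycinnamate (lactone ring of the coumarin, formed last).
3. Cinnamate ⇐ key step: Mg(OMe)2 opens a 4-alkoxy-2-pyranone at its lactone carbonyl (future C8a) and the chain recloses by Claisen acylation C4a→C8a. The benzene ring is built from the sacrificed pyranone ring, whose 4-alkoxy group has already fixed O7.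
4. Pyranone precursor ⇐ lateral hydroxymethylation, then oxidation/Wittig olefination at the 6-methyl group ⇐ Mitsunobu etherification of triacetic acid lactone with the side-chain alcohol.
5. Side-chain alcohol ⇐ diethyl L-tartrate (C8'–C11', both stereocentres; dioxolane ring formed first), two zirconium-catalysed carboaluminations and one Negishi coupling for the two (E)-trisubstituted alkenes.

Key step: step 13

Remark: the (9'S,10'R) diol is taken as the threo diol of (2R,3R)-tartrate carried through with retention (C9' changes descriptor only because its carboxyl carbon becomes the C8' methylene); the tertiary C11' hydroxyl stays unprotected, each organometallic step spending one extra equivalent on it.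

Locants: coumarin locants are also used for the corresponding atoms of the pyranone precursor (pyranone C2 = C8a, C3 = C8, C4 = C7, C5 = C6, C6 = C5, exocyclic CH2 = C4a). Primed locants belong to the side chain. Sc = (2E,6E)-8-[(4S,5R)-5-(2-hydroxypropan-2-yl)-2,2-dimethyl-1,3-dioxolan-4-yl]-3,7-dimethylocta-2,6-dien-1-yl, the side chain as its 9',10'-acetonide.

## Route

Step 1
Reactants: 1 diethyl L-tartrate, diethyl (2R,3R)-2,3-dihydroxybutanedioate
Product: 2 diethyl (4R,5R)-2,2-dimethyl-1,3-dioxolane-4,5-dicarboxylate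
Conditions: 2,2-dimethoxypropane, TsOH·H2O (cat.), cyclohexane, reflux (MeOH distilled off)
Reagents that add atoms: 2,2-dimethoxypropane, COC(C)(C)OC
Why: Acid-catalysed transketalisation closes the trans-dioxolane on the threo diol and is driven by removal of methanol; neither stereocentre is touched.

Step 2
Reactants: 2 diethyl (4R,5R)-2,2-dimethyl-1,3-dioxolane-4,5-dicarboxylate
Product: 3 ethyl (4R,5S)-5-(hydroxymethyl)-2,2-dimethyl-1,3-dioxolane-4-carboxylate
Conditions: NaBH4 (0.6 equiv), EtOH, 0 → 23 °C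
Reagents that add atoms: none
Why: Borohydride reduction of an α-alkoxy-activated ester with limiting hydride should stop at the mono-alcohol of the C2-symmetric diester (recovered 2 is recycled), without epimerising the trans-dioxolane.

Step 3
Reactants: 3 ethyl (4R,5S)-5-(hydroxymethyl)-2,2-dimethyl-1,3-dioxolane-4-carboxylate
Product: 4 2-[(4R,5S)-5-(hydroxymethyl)-2,2-dimethyl-1,3-dioxolan-4-yl]propan-2-ol
Conditions: MeMgBr (3.5 equiv), THF, 0 → 23 °C; aq. NH4Cl
Reagents that add atoms: methylmagnesium bromide, C[Mg]Br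
Why: Double Grignard addition to the remaining ester gives the tertiary carbinol (future C11'); addition outruns enolisation, so the adjacent stereocentre (future C10') is retained.

Step 4
Reactants: 4 2-[(4R,5S)-5-(hydroxymethyl)-2,2-dimethyl-1,3-dioxolan-4-yl]propan-2-ol
Product: 5 2-[(4R,5R)-5-(iodomethyl)-2,2-dimethyl-1,3-dioxolan-4-yl]propan-2-ol
Conditions: I2, PPh3, imidazole, CH2Cl2, 0 → 23 °C
Reagents that add atoms: iodine, II
Why: Appel-type iodination activates only the primary alcohol; the tertiary hydroxyl is inert and cannot close onto C8' across the trans-fused dioxolane.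

Step 5
Reactants: 5 2-[(4R,5R)-5-(iodomethyl)-2,2-dimethyl-1,3-dioxolan-4-yl]propan-2-ol
Product: 6 2-[(4R,5S)-2,2-dimethyl-5-(prop-2-yn-1-yl)-1,3-dioxolan-4-yl]propan-2-ol
Conditions: LiC≡CH·H2NCH2CH2NH2 (3 equiv), DMSO, 15 → 23 °C
Reagents that add atoms: lithium acetylide–ethylenediamine complex, [Li+].[C-]#C.NCCN
Why: SN2 alkynylation of the primary iodide by acetylide in a dipolar aprotic solvent takes place at C8' and leaves C9' and C10' unchanged.

Step 6
Reactants: 6 2-[(4R,5S)-2,2-dimethyl-5-(prop-2-yn-1-yl)-1,3-dioxolan-4-yl]propan-2-ol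
Product: 8 2-[(4R,5S)-5-[(2E)-3-iodo-2-methylprop-2-en-1-yl]-2,2-dimethyl-1,3-dioxolan-4-yl]propan-2-ol, via alkenylalane 7 (not isolated)
Conditions: Me3Al (4 equiv), Cp2ZrCl2 (0.3 equiv), CH2Cl2, 0 → 23 °C; then I2, THF, −30 → 0 °C
Reagents that add atoms: trimethylaluminium, C[Al](C)C; iodine, II
Why: Zirconium-catalysed carboalumination adds methyl and aluminium syn across the terminal alkyne (methyl to the internal carbon), and iodinolysis with retention should give the (E)-iodide, which fixes the C6'=C7' geometry.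

Step 7
Reactants: 8 2-[(4R,5S)-5-[(2E)-3-iodo-2-methylprop-2-en-1-yl]-2,2-dimethyl-1,3-dioxolan-4-yl]propan-2-ol; 9 (4-bromobut-1-yn-1-yl)trimethylsilane
Product: 11 2-[(4R,5S)-2,2-dimethyl-5-[(2E)-2-methyl-7-(trimethylsilyl)hept-2-en-6-yn-1-yl]-1,3-dioxolan-4-yl]propan-2-ol, via alkylzinc bromide 10 (not isolated)
Conditions: 9 (2.5 equiv), Zn dust, LiCl, THF, 50 °C; then 8, Pd(PPh3)4 (5 mol %), THF, 23 °C
Reagents that add atoms: none
Why: Negishi coupling of an alkenyl iodide with a primary alkylzinc halide proceeds with retention of the alkene geometry, and the excess alkylzinc tolerates the free tertiary hydroxyl.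

Step 8
Reactants: 11 2-[(4R,5S)-2,2-dimethyl-5-[(2E)-2-methyl-7-(trimethylsilyl)hept-2-en-6-yn-1-yl]-1,3-dioxolan-4-yl]propan-2-ol
Product: 12 2-[(4R,5S)-2,2-dimethyl-5-[(2E)-2-methylhept-2-en-6-yn-1-yl]-1,3-dioxolan-4-yl]propan-2-ol
Conditions: K2CO3, MeOH, 23 °C
Reagents that add atoms: none
Why: Base-catalysed methanolysis of the alkynyl C–Si bond (protodesilylation) frees the terminal alkyne and touches nothing else.

Step 9
Reactants: 12 2-[(4R,5S)-2,2-dimethyl-5-[(2E)-2-methylhept-2-en-6-yn-1-yl]-1,3-dioxolan-4-yl]propan-2-ol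
Product: 14 Sc-OH, (2E,6E)-8-[(4S,5R)-5-(2-hydroxypropan-2-yl)-2,2-dimethyl-1,3-dioxolan-4-yl]-3,7-dimethylocta-2,6-dien-1-ol, via alkenylalane 13 (not isolated)
Conditions: Me3Al (4 equiv), Cp2ZrCl2 (0.3 equiv), CH2Cl2, 23 °C; volatiles removed; n-BuLi, THF, −78 → 0 °C; (CH2O)n, 23 °C
Reagents that add atoms: trimethylaluminium, C[Al](C)C; paraformaldehyde (as formaldehyde), C=O
Why: A second zirconium-catalysed syn-carboalumination, followed by hydroxymethylation of the derived alkenylalanate with retention, should set the (2'E) allylic alcohol; the existing alkene is inert to the reagent.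

Step 10
Reactants: 14 Sc-OH; 15 4-hydroxy-6-methyl-2H-pyran-2-one (triacetic acid lactone)
Product: 16 6-methyl-4-(Sc-oxy)-2H-pyran-2-one
Conditions: PPh3, DIAD, THF, 0 → 23 °C
Reagents that add atoms: none
Why: Mitsunobu etherification: the acidic vinylogous-acid hydroxyl of 15 is alkylated at O4 by the primary allylic oxyphosphonium ion (SN2, tertiary hydroxyl inert), which fixes O7 as the only etherified oxygen before any arene exists.

Step 11
Reactants: 16 6-methyl-4-(Sc-oxy)-2H-pyran-2-one
Product: 18 6-(2-hydroxyethyl)-4-(Sc-oxy)-2H-pyran-2-one, via lithiated pyranone 17 (not isolated)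
Conditions: LiN(i-Pr)2 (2.2 equiv), THF, −78 °C; CH2O (gas, 1.5 equiv), −78 °C; AcOH
Reagents that add atoms: formaldehyde, C=O
Why: Lateral (vinylogous) deprotonation of the 6-methyl group gives the extended dienolate, which adds to formaldehyde at the exocyclic carbon in an aldol-type hydroxymethylation; a cold acidic quench avoids loss of water.

Step 12
Reactants: 18 6-(2-hydroxyethyl)-4-(Sc-oxy)-2H-pyran-2-one; 19 tert-butyl 2-(triphenyl-λ5-phosphanylidene)acetate
Product: 21 tert-butyl (2E)-4-[2-oxo-4-(Sc-oxy)-2H-pyran-6-yl]but-2-enoate, via aldehyde 20 (not isolated)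
Conditions: Dess–Martin periodinane, NaHCO3, CH2Cl2, 0 °C; then 19 (2.5 equiv), 0 → 23 °C
Reagents that add atoms: none
Why: Dess–Martin oxidation followed in the same flask by Wittig olefination traps the enolisable aldehyde as it forms, the stabilised ylide giving the (E)-enoate; migration of the double bond towards the pyranone would be harmless, since both isomers give the same anion in step 13.

Step 13
Reactants: 21 tert-butyl (2E)-4-[2-oxo-4-(Sc-oxy)-2H-pyran-6-yl]but-2-enoate
Product: 23 tert-butyl (2E)-3-[2,6-dihydroxy-4-(Sc-oxy)phenyl]prop-2-enoate, via ring-opened methyl ester 22 (not isolated)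
Conditions: Mg(OMe)2 (5 equiv), MeOH, Ar, 23 → 65 °C; then AcOH, 0 °C
Reagents that add atoms: none
Why: Proposed new method: methoxide should add to the lactone carbonyl (C8a) of the 4-alkoxy-2-pyranone and open it to the magnesium enolate of the C5 ketone, which unmasks the chain methyl ester C8a / enol ether C7 / ketone C5 / vinylogous tert-butyl ester C4–C3–C2 (22), whereupon the doubly activated C4a carbanion acylates C8a, methoxide leaves and enolisation of the cyclohexenedione gives the arene, so that 23 is an isomer of 21. The closest known reactions are the Mg(OMe)2-induced opening and Claisen recyclisation of 4-hydroxy-6-(2-oxoalkyl)-2-pyranones to acylphloroglucinols and the alkoxide opening of 4-alkoxy-6-alkyl-2-pyranones to 3-alkoxy-5-oxoalk-2-enoates; what is new is a 4-alkoxy pyranone whose nucleophilic carbon is activated by a vinylogous ester. The benzo ring (C4a, C5, C6, C7, C8, C8a) closes 6-exo-trig at the ester carbonyl, an allowed enolate closure whether counted as 6-(enolendo) through the C5 enolate or as 6-(enolexo) through the dienolate of the C2 ester. No stereocentre is formed, and C9' and C10' in the acetonide are remote from the reacting atoms. The step needs C-acylation of C8a by C4a to beat closure of C6 onto the C2 ester, exchange of the C7 alkoxy group by methoxide and retro-Claisen scission of the chain: the cis C7=C8 geometry inherited from the pyranone holds C8a beside C4a, the (E)-C3=C4 bond and the hindered tert-butyl ester keep C2 out of reach, and magnesium chelation of the 1,3-dioxygenated chain tempers the nucleophilicity of methoxide. Reclosure through oxygen only returns 21, so aromatisation is the one irreversible exit.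

Step 14
Reactants: 23 tert-butyl (2E)-3-[2,6-dihydroxy-4-(Sc-oxy)phenyl]prop-2-enoate
Product: 25 5-hydroxy-7-(Sc-oxy)-2H-chromen-2-one, via (Z)-cinnamate 24 (not isolated)
Conditions: hν (365 nm), DBU (1 equiv), degassed MeCN (2 mM), 23 °C
Reagents that add atoms: none
Why: Photochemical E→Z isomerisation of the 2-hydroxycinnamate places either of the two equivalent phenols beside the ester, and base-assisted intramolecular transesterification (lactonisation, loss of tert-butanol) should drain the (Z)-isomer from the photoequilibrium.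

Step 15
Reactants: 25 5-hydroxy-7-(Sc-oxy)-2H-chromen-2-one
Product: 26 5-hydroxy-7-{[(2E,6E,9S,10R)-9,10,11-trihydroxy-3,7,11-trimethyldodeca-2,6-dien-1-yl]oxy}-2H-chromen-2-one (target)
Conditions: AcOH/H2O (4:1), 40 °C
Reagents that add atoms: none
Why: Acid-catalysed hydrolysis of the strained trans-dioxolane under conditions mild enough for the allyl aryl ether, the alkenes and the tertiary alcohol; C9' and C10' keep their C–O bonds and hence their configuration.

## Compound list

1 | diethyl L-tartrate, diethyl (2R,3R)-2,3-dihydroxybutanedioate | CCOC(=O)[C@H](O)[C@@H](O)C(=O)OCC | starting material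
2 | diethyl (4R,5R)-2,2-dimethyl-1,3-dioxolane-4,5-dicarboxylate | CCOC(=O)[C@H](OC1(C)C)[C@@H](O1)C(=O)OCC | intermediate
3 | ethyl (4R,5S)-5-(hydroxymethyl)-2,2-dimethyl-1,3-dioxolane-4-carboxylate | OC[C@H](OC1(C)C)[C@@H](O1)C(=O)OCC | intermediate
4 | 2-[(4R,5S)-5-(hydroxymethyl)-2,2-dimethyl-1,3-dioxolan-4-yl]propan-2-ol | OC[C@H](OC1(C)C)[C@@H](O1)C(C)(C)O | intermediate
5 | 2-[(4R,5R)-5-(iodomethyl)-2,2-dimethyl-1,3-dioxolan-4-yl]propan-2-ol | IC[C@H](OC1(C)C)[C@@H](O1)C(C)(C)O | intermediate
6 | 2-[(4R,5S)-2,2-dimethyl-5-(prop-2-yn-1-yl)-1,3-dioxolan-4-yl]propan-2-ol | C#CC[C@H](OC1(C)C)[C@@H](O1)C(C)(C)O | intermediate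
7 | (E)-alkenyldimethylalane from 6 (dimethylaluminium alkoxide at C11') | C[Al](C)/C=C(\C)C[C@H](OC1(C)C)[C@@H](O1)C(C)(C)O[Al](C)C | intermediate
8 | 2-[(4R,5S)-5-[(2E)-3-iodo-2-methylprop-2-en-1-yl]-2,2-dimethyl-1,3-dioxolan-4-yl]propan-2-ol | I/C=C(\C)C[C@H](OC1(C)C)[C@@H](O1)C(C)(C)O | intermediate
9 | (4-bromobut-1-yn-1-yl)trimethylsilane | C[Si](C)(C)C#CCCBr | starting material
10 | [4-(trimethylsilyl)but-3-yn-1-yl]zinc bromide | C[Si](C)(C)C#CCC[Zn]Br | intermediate
11 | 2-[(4R,5S)-2,2-dimethyl-5-[(2E)-2-methyl-7-(trimethylsilyl)hept-2-en-6-yn-1-yl]-1,3-dioxolan-4-yl]propan-2-ol | C[Si](C)(C)C#CCC/C=C(\C)C[C@H](OC1(C)C)[C@@H](O1)C(C)(C)O | intermediate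
12 | 2-[(4R,5S)-2,2-dimethyl-5-[(2E)-2-methylhept-2-en-6-yn-1-yl]-1,3-dioxolan-4-yl]propan-2-ol | C#CCC/C=C(\C)C[C@H](OC1(C)C)[C@@H](O1)C(C)(C)O | intermediate
13 | (1E,5E)-dienyldimethylalane from 12 (dimethylaluminium alkoxide at C11') | C[Al](C)/C=C(\C)CC/C=C(\C)C[C@H](OC1(C)C)[C@@H](O1)C(C)(C)O[Al](C)C | intermediate
14 | Sc-OH, (2E,6E)-8-[(4S,5R)-5-(2-hydroxypropan-2-yl)-2,2-dimethyl-1,3-dioxolan-4-yl]-3,7-dimethylocta-2,6-dien-1-ol | OC/C=C(\C)CC/C=C(\C)C[C@H](OC1(C)C)[C@@H](O1)C(C)(C)O | intermediate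
15 | 4-hydroxy-6-methyl-2H-pyran-2-one (triacetic acid lactone) | Cc1cc(O)cc(=O)o1 | starting material
16 | 6-methyl-4-(Sc-oxy)-2H-pyran-2-one | C/C(=C\COc1cc(=O)oc(C)c1)CC/C=C(\C)C[C@H](OC1(C)C)[C@@H](O1)C(C)(C)O | intermediate
17 | 6-(lithiomethyl) derivative of 16 (extended lithium dienolate, lithium alkoxide at C11') | C/C(=C\COc1cc(=O)oc(C[Li])c1)CC/C=C(\C)C[C@H](OC1(C)C)[C@@H](O1)C(C)(C)O[Li] | intermediate
18 | 6-(2-hydroxyethyl)-4-(Sc-oxy)-2H-pyran-2-one | C/C(=C\COc1cc(=O)oc(CCO)c1)CC/C=C(\C)C[C@H](OC1(C)C)[C@@H](O1)C(C)(C)O | intermediate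
19 | tert-butyl 2-(triphenyl-λ5-phosphanylidene)acetate | CC(C)(C)OC(=O)C=P(c1ccccc1)(c1ccccc1)c1ccccc1 | starting material
20 | 2-[2-oxo-4-(Sc-oxy)-2H-pyran-6-yl]acetaldehyde | C/C(=C\COc1cc(=O)oc(CC=O)c1)CC/C=C(\C)C[C@H](OC1(C)C)[C@@H](O1)C(C)(C)O | intermediate
21 | tert-butyl (2E)-4-[2-oxo-4-(Sc-oxy)-2H-pyran-6-yl]but-2-enoate | C/C(=C\COc1cc(=O)oc(C/C=C/C(=O)OC(C)(C)C)c1)CC/C=C(\C)C[C@H](OC1(C)C)[C@@H](O1)C(C)(C)O | intermediate
22 | 1-tert-butyl 9-methyl (2E,7E)-5-oxo-7-(Sc-oxy)nona-2,7-dienedioate | COC(=O)/C=C(\CC(=O)C/C=C/C(=O)OC(C)(C)C)OC/C=C(\C)CC/C=C(\C)C[C@H](OC1(C)C)[C@@H](O1)C(C)(C)O | intermediate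
23 | tert-butyl (2E)-3-[2,6-dihydroxy-4-(Sc-oxy)phenyl]prop-2-enoate | C/C(=C\COc1cc(O)c(/C=C/C(=O)OC(C)(C)C)c(O)c1)CC/C=C(\C)C[C@H](OC1(C)C)[C@@H](O1)C(C)(C)O | intermediate
24 | tert-butyl (2Z)-3-[2,6-dihydroxy-4-(Sc-oxy)phenyl]prop-2-enoate | C/C(=C\COc1cc(O)c(/C=C\C(=O)OC(C)(C)C)c(O)c1)CC/C=C(\C)C[C@H](OC1(C)C)[C@@H](O1)C(C)(C)O | intermediate
25 | 5-hydroxy-7-(Sc-oxy)-2H-chromen-2-one | C/C(=C\COc1cc(O)c2ccc(=O)oc2c1)CC/C=C(\C)C[C@H](OC1(C)C)[C@@H](O1)C(C)(C)O | intermediate
26 | 5-hydroxy-7-{[(2E,6E,9S,10R)-9,10,11-trihydroxy-3,7,11-trimethyldodeca-2,6-dien-1-yl]oxy}-2H-chromen-2-one | C/C(=C\COc1cc(O)c2ccc(=O)oc2c1)CC/C=C(\C)C[C@H](O)[C@@H](O)C(C)(C)O | target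

## Step count and risks

Total step count: 15. Longest linear sequence: 15 steps (1 → 26); compounds 9, 15 and 19 are bought.

Steps most likely to fail:

1. Step 13 (proposed new method). The pyranone may fail to open because the substrate rests as its delocalised C4a anion, or methoxide may exchange the C7 alkoxy group or cut the unmasked chain by retro-Claisen scission before the ring closes. The fallback uses known chemistry and runs from 14 to 25. Appel bromination of 14 (CBr4, PPh3, CH2Cl2, 0 °C) should give the allylic bromide 2-[(4R,5S)-5-[(2E,6E)-8-bromo-2,6-dimethylocta-2,6-dien-1-yl]-2,2-dimethyl-1,3-dioxolan-4-yl]propan-2-ol F1. This alkylates commercial 5,7-dihydroxy-2H-chromen-2-one (K2CO3, 1 equiv, acetone, 23 °C) at the more acidic 7-hydroxyl, which is vinylogous to the lactone carbonyl, and gives 25 directly; step 15 then follows.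

2. Step 12. The heteroarylacetaldehyde 20 may enolise and self-condense before the ylide traps it, and the new double bond may wander. The fallback runs from 16 to 21 and leaves out 18 and 20. Lateral deprotonation of 16 as in step 11 (LiN(i-Pr)2, THF, −78 °C) and transmetallation with ZnCl2 should give the chlorozinc derivative of 16 F2. Negishi coupling of this with tert-butyl (2E)-3-iodoprop-2-enoate F3 (Pd(P(t-Bu)3)2 cat., THF, 0 → 23 °C) should give 21 with retention of the (E)-geometry. The iodide is made from commercial (2E)-3-iodoprop-2-enoic acid and tert-butyl 2,2,2-trichloroacetimidate (CH2Cl2, 23 °C). The coupling is stopped as soon as the iodide is consumed, because zerovalent palladium can ionise the allylic pyranonyl ether.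

3. Step 14. Lactonisation onto the hindered tert-butyl ester may be slow, so that the (Z)-ester only reaches its photostationary share, and the coumarin formed may photodimerise on long irradiation. The fallback runs from 23 to 25 without light, by nucleophilic catalysis with PBu3 (20 mol %, MeOH, 65 °C). Reversible conjugate addition of the phosphine turns the C3–C4 bond into a single bond, the phenoxide lactonises and the phosphine is eliminated; this is a known way from (E)-2-hydroxycinnamic esters to coumarins. No new compound is made on the way (F0).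

## Further compounds

F1 | step 13 | 2-[(4R,5S)-5-[(2E,6E)-8-bromo-2,6-dimethylocta-2,6-dien-1-yl]-2,2-dimethyl-1,3-dioxolan-4-yl]propan-2-ol | BrC/C=C(\C)CC/C=C(\C)C[C@H](OC1(C)C)[C@@H](O1)C(C)(C)O
F2 | step 12 | chlorozinc derivative of 16, 6-[(chlorozincio)methyl]-4-(Sc-oxy)-2H-pyran-2-one with chlorozinc alkoxide at C11' | C/C(=C\COc1cc(=O)oc(C[Zn]Cl)c1)CC/C=C(\C)C[C@H](OC1(C)C)[C@@H](O1)C(C)(C)O[Zn]Cl
F3 | step 12 | tert-butyl (2E)-3-iodoprop-2-enoate | CC(C)(C)OC(=O)/C=C/I
F0 | step 14 | none | none
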